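## Retrosynthetic overview

1. Target ⇒ macrocyclic diene diol; the secondary C2 hydroxyl is acetylated last, the tertiary C11 hydroxyl stays free.
2. 14-membered carbocycle ⇒ opened at the C6–C7 diene σ-bond: palladium-catalysed ring-closing coupling of a C7 alkenyl iodide with a C6 alkenylalane made in the same flask by methylalumination of a terminal alkyne (brings in the C5 methyl and the E geometry).
3. Seco diol ⇒ chelation-controlled MeMgBr addition to a 2-acyloxolane (sets C11); oxolane ⇒ Shi epoxidation of an E trisubstituted alkene and 5-exo opening by the C12 hydroxyl (sets C1 and C2).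
4. Acyclic ketone ⇒ three fragments: enolate allylation (C9–C10) with an east iodoallyl bromide from propargyl alcohol; sp3–sp2 Negishi coupling (C14–C1) of a central alkylzinc from (R)-α-hydroxy-γ-butyrolactone (source of C12) with a west alkenyl iodide from pent-3-yn-1-ol and ethynyltrimethylsilane.
5. Ring order: oxolane first (step 11), 14-membered ring second (step 13).

Assumption: the SMILES is taken as the absolute configuration, (1S,2R,5E,7E,11S,12R) in 15-oxabicyclo[10.2.1]pentadecane numbering (used for all atom numbers here), and (R)-α-hydroxy-γ-butyrolactone is taken as commercial.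

## Route

Step 1
Reactants: 1 pent-3-yn-1-ol
Product: 3 (3E)-4-iodopent-3-en-1-ol, via alkenylzirconocene chloride 2 (not isolated)
Conditions: Cp2Zr(H)Cl (2.3 equiv), THF, 23 → 45 °C; then I2, 0 °C
Reagents that add atoms: iodine, `[I][I]`
Why: Hydrozirconation–iodination: Cp2Zr(H)Cl adds syn across the internal alkyne, excess reagent equilibrates zirconium to the less hindered methyl-bearing carbon, and iodinolysis with retention gives the E alkenyl iodide, the hydroxyl riding through as its zirconium alkoxide.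

Step 2
Reactants: 3 (3E)-4-iodopent-3-en-1-ol
Product: 4 (3E)-4-iodopent-3-en-1-yl trifluoromethanesulfonate
Conditions: Tf2O, pyridine, CH2Cl2, −78 → −30 °C (used crude)
Reagents that add atoms: trifluoromethanesulfonic anhydride, `O=S(=O)(OS(=O)(=O)C(F)(F)F)C(F)(F)F`
Why: O-Sulfonylation of the primary alcohol gives a triflate that is substituted at low temperature, where elimination of the homoallylic system is slow.

Step 3
Reactants: 4 (3E)-4-iodopent-3-en-1-yl trifluoromethanesulfonate; 5 ethynyltrimethylsilane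
Product: 7 trimethyl[(5E)-6-iodohept-5-en-1-yn-1-yl]silane, via lithium acetylide 6 (not isolated)
Conditions: 5, n-BuLi, THF, −78 °C; then 4, DMPU, −78 → −20 °C
Reagents that add atoms: none
Why: SN2 alkylation of a lithium acetylide by a primary triflate; the alkenyl iodide is inert to the acetylide and the silyl group blocks the alkyne terminus during the later base-mediated steps.

Step 4
Reactants: 8 (3R)-3-hydroxyoxolan-2-one
Product: 9 (3R)-3-[(triethylsilyl)oxy]oxolan-2-one
Conditions: Et3SiCl, imidazole, DMF, 0 → 23 °C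
Reagents that add atoms: chlorotriethylsilane, `CC[Si](Cl)(CC)CC`
Why: Imidazole-promoted silylation protects the secondary hydroxyl without touching the stereocentre that becomes C12.

Step 5
Reactants: 9 (3R)-3-[(triethylsilyl)oxy]oxolan-2-one
Product: 10 (3R)-5-hydroxy-3-[(triethylsilyl)oxy]pentan-2-one (in equilibrium with its cyclic hemiketal)
Conditions: MeLi (1.05 equiv), THF, −78 °C; AcOH quench at −78 °C
Reagents that add atoms: methyllithium, `[Li]C`
Why: Mono-addition of an organolithium to a lactone: the tetrahedral lithium hemiketal alkoxide is stable at −78 °C and gives the methyl ketone only on protonation, so no second addition occurs.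

Step 6
Reactants: 10 (3R)-5-hydroxy-3-[(triethylsilyl)oxy]pentan-2-one
Product: 11 (3R)-5-iodo-3-[(triethylsilyl)oxy]pentan-2-one
Conditions: I2, PPh3, imidazole, CH2Cl2, 0 °C
Reagents that add atoms: iodine, `[I][I]`
Why: Appel-type (Garegg–Samuelsson) iodination of the primary hydroxyl of the open-chain tautomer, which is drained from the hemiketal equilibrium.

Step 7
Reactants: 11 (3R)-5-iodo-3-[(triethylsilyl)oxy]pentan-2-one; 7 trimethyl[(5E)-6-iodohept-5-en-1-yn-1-yl]silane
Product: 13 (3R,6E)-6-methyl-3-[(triethylsilyl)oxy]-11-(trimethylsilyl)undec-6-en-10-yn-2-one, via alkylzinc iodide 12 (not isolated)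
Conditions: 11, Zn (dust, activated), LiCl, THF, 30 °C; then 7, Pd(OAc)2 (2 mol %), SPhos (4 mol %), THF, 23 °C
Reagents that add atoms: none
Why: Palladium-catalysed Negishi sp3–sp2 cross-coupling: zinc inserts into the primary C–I bond to give a ketone-tolerant alkylzinc (no leaving group β to zinc) that couples with the alkenyl iodide with retention of the E geometry, forming C14–C1.

Step 8
Reactants: 14 prop-2-yn-1-ol
Product: 16 (2Z)-3-iodo-2-(propan-2-yl)prop-2-en-1-ol, via alkenylmagnesium alkoxide 15 (not isolated)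
Conditions: iPrMgCl (2.5 equiv), CuI (10 mol %), THF, −10 → 23 °C; then I2, −20 °C
Reagents that add atoms: isopropylmagnesium chloride, `CC(C)[Mg]Cl`; iodine, `[I][I]`
Why: Copper-catalysed anti-carbomagnesiation of propargyl alcohol (Duboudin–Jousseaume reaction): the alkoxide directs isopropyl to the internal carbon and magnesium to the terminal carbon cis to CH2O, and iodinolysis with retention gives the Z iodide.

Step 9
Reactants: 16 (2Z)-3-iodo-2-(propan-2-yl)prop-2-en-1-ol
Product: 17 (1Z)-2-(bromomethyl)-1-iodo-3-methylbut-1-ene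
Conditions: CBr4, PPh3, CH2Cl2, 0 °C
Reagents that add atoms: tetrabromomethane, `BrC(Br)(Br)Br`
Why: Appel bromination of the primary allylic alcohol under neutral conditions, without allylic transposition or loss of alkene geometry.

Step 10
Reactants: 13 (3R,6E)-6-methyl-3-[(triethylsilyl)oxy]-11-(trimethylsilyl)undec-6-en-10-yn-2-one; 17 (1Z)-2-(bromomethyl)-1-iodo-3-methylbut-1-ene
Product: 19 (1E,6R,9E)-1-iodo-9-methyl-2-(propan-2-yl)-6-[(triethylsilyl)oxy]-14-(trimethylsilyl)tetradeca-1,9-dien-13-yn-5-one, via lithium enolate 18 (not isolated)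
Conditions: LiN(iPr)2 (1.1 equiv), THF, −78 °C; then 17, −78 → −40 °C
Reagents that add atoms: none
Why: Kinetic enolate alkylation: LiN(iPr)2 removes a methyl proton in preference to the hindered silyloxy-bearing methine, and the enolate displaces the primary allylic bromide (SN2), forming C9–C10 with both alkene geometries untouched.

Step 11
Reactants: 19 (1E,6R,9E)-1-iodo-9-methyl-2-(propan-2-yl)-6-[(triethylsilyl)oxy]-14-(trimethylsilyl)tetradeca-1,9-dien-13-yn-5-one
Product: 21 (4E)-1-{(2R,5S)-5-[(1R)-1-hydroxy-5-(trimethylsilyl)pent-4-yn-1-yl]-5-methyloxolan-2-yl}-5-iodo-4-(propan-2-yl)pent-4-en-1-one, via epoxide 20 (not isolated)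
Conditions: 1,2:4,5-di-O-isopropylidene-β-D-erythro-2,3-hexodiulo-2,6-pyranose (D-fructose-derived Shi ketone, 0.3 equiv), KHSO5 (as 2KHSO5·KHSO4·K2SO4), K2CO3, Bu4NHSO4 (cat.), MeCN/CH2(OMe)2/aq. Na2B4O7 buffer, 0 °C; then crude, pyridinium p-toluenesulfonate, MeOH/CH2Cl2, 0 → 23 °C
Reagents that add atoms: potassium peroxymonosulfate, `[K+].[O-]S(=O)(=O)OO`
Why: Shi asymmetric epoxidation then acid-induced 5-exo epoxide opening: the D-fructose-derived dioxirane epoxidises the electron-rich E trisubstituted alkene to the (R,R)-epoxide (the iodoalkene and silylalkyne are electron-poor and much slower), and after methanolysis of the silyl ether the C12 hydroxyl attacks the tertiary epoxide carbon with inversion, setting C1 (S), C2 (R) and the cis-2,5-disubstituted oxolane.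

Step 12
Reactants: 21 (4E)-1-{(2R,5S)-5-[(1R)-1-hydroxy-5-(trimethylsilyl)pent-4-yn-1-yl]-5-methyloxolan-2-yl}-5-iodo-4-(propan-2-yl)pent-4-en-1-one
Product: 23 (1R)-1-{(2S,5R)-5-[(2S,5E)-2-hydroxy-6-iodo-5-(propan-2-yl)hex-5-en-2-yl]-2-methyloxolan-2-yl}pent-4-yn-1-ol, via silylalkyne diol 22 (not isolated)
Conditions: MeMgBr (4 equiv), THF, −78 °C; then MeOH, K2CO3 (cat.), 23 °C
Reagents that add atoms: methylmagnesium bromide, `C[Mg]Br`
Why: Chelation-controlled Grignard addition (Cram chelate): magnesium bridges the ketone oxygen and the oxolane oxygen, so methyl adds from the face of the C12 hydrogen and sets C11 (S); methanol/K2CO3 added to the same flask then cleaves the alkynyl C–Si bond.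

Step 13
Reactants: 23 (1R)-1-{(2S,5R)-5-[(2S,5E)-2-hydroxy-6-iodo-5-(propan-2-yl)hex-5-en-2-yl]-2-methyloxolan-2-yl}pent-4-yn-1-ol
Product: 25 (1S,2R,5E,7E,11S,12R)-1,5,11-trimethyl-8-(propan-2-yl)-15-oxabicyclo[10.2.1]pentadeca-5,7-diene-2,11-diol, via alkenylalane 24 (not isolated)
Conditions: AlMe3 (5 equiv), Cp2ZrCl2 (0.5 equiv), CH2Cl2, 0 → 23 °C; volatiles removed in vacuo; then syringe-pump addition (10 h) to Pd(P(t-Bu)3)2 (10 mol %), ZnCl2 (20 mol %), THF, 45 °C, final 0.002 M; aqueous work-up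
Reagents that add atoms: trimethylaluminium, `C[Al](C)C`
Why: Proposed new method: one-flask zirconium-catalysed methylalumination of the terminal alkyne (syn, methyl to the internal carbon, fixing the E trisubstituted alkene and placing aluminium on C6) in the presence of the remote alkenyl iodide, which is inert to AlMe3/Cp2ZrCl2, followed by ring-closing alkenyl–alkenyl coupling under zerovalent palladium/ZnCl2 co-catalysis (oxidative addition into the C7–I bond with retention, Al-to-Zn-to-Pd alkenyl transfer that outpaces methyl transfer, reductive elimination at high dilution) forms C6–C7 and the 14-membered ring with both hydroxyls masked as aluminium alkoxides; the closest known chemistry is the intermolecular Negishi carboalumination/palladium-catalysed alkenylalane–alkenyl iodide coupling and macrocyclising Stille or Suzuki diene couplings, whereas ring closure by an alkenylalane generated alongside its own alkenyl iodide partner has, to the best of my knowledge, not been shown.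

Step 14
Reactants: 25 (1S,2R,5E,7E,11S,12R)-1,5,11-trimethyl-8-(propan-2-yl)-15-oxabicyclo[10.2.1]pentadeca-5,7-diene-2,11-diol
Product: 26 (1S,2R,5E,7E,11S,12R)-11-hydroxy-1,5,11-trimethyl-8-(propan-2-yl)-15-oxabicyclo[10.2.1]pentadeca-5,7-dien-2-yl acetate
Conditions: Ac2O, pyridine, 4-(dimethylamino)pyridine (5 mol %), CH2Cl2, 0 → 23 °C
Reagents that add atoms: acetic anhydride, `CC(=O)OC(C)=O`
Why: Nucleophile-catalysed acylation acetylates the secondary hydroxyl, while the hindered tertiary hydroxyl does not react under these conditions.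

## Compound list

1 | pent-3-yn-1-ol | `CC#CCCO` | starting material
2 | alkenylzirconocene chloride: chlorobis(cyclopentadienyl)[(2E)-5-{[chlorobis(cyclopentadienyl)zirconio]oxy}pent-2-en-2-yl]zirconium | `Cl[Zr](OCC/C=C(C)/[Zr](Cl)(C1C=CC=C1)C1C=CC=C1)(C1C=CC=C1)C1C=CC=C1` | intermediate
3 | (3E)-4-iodopent-3-en-1-ol | `OCC/C=C(C)/I` | intermediate
4 | (3E)-4-iodopent-3-en-1-yl trifluoromethanesulfonate | `FC(F)(F)S(=O)(=O)OCC/C=C(C)/I` | intermediate
5 | ethynyltrimethylsilane | `C#C[Si](C)(C)C` | starting material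
6 | lithium acetylide: lithium (trimethylsilyl)acetylide | `[Li]C#C[Si](C)(C)C` | intermediate
7 | trimethyl[(5E)-6-iodohept-5-en-1-yn-1-yl]silane | `C[Si](C)(C)C#CCC/C=C(C)/I` | intermediate
8 | (3R)-3-hydroxyoxolan-2-one | `O[C@@H]1CCOC1=O` | starting material
9 | (3R)-3-[(triethylsilyl)oxy]oxolan-2-one | `CC[Si](CC)(CC)O[C@@H]1CCOC1=O` | intermediate
10 | (3R)-5-hydroxy-3-[(triethylsilyl)oxy]pentan-2-one | `CC(=O)[C@H](O[Si](CC)(CC)CC)CCO` | intermediate
11 | (3R)-5-iodo-3-[(triethylsilyl)oxy]pentan-2-one | `CC(=O)[C@H](O[Si](CC)(CC)CC)CCI` | intermediate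
12 | alkylzinc iodide: iodo{(3R)-4-oxo-3-[(triethylsilyl)oxy]pentyl}zinc | `CC(=O)[C@H](O[Si](CC)(CC)CC)CC[Zn]I` | intermediate
13 | (3R,6E)-6-methyl-3-[(triethylsilyl)oxy]-11-(trimethylsilyl)undec-6-en-10-yn-2-one | `CC(=O)[C@H](O[Si](CC)(CC)CC)CC/C(C)=C/CCC#C[Si](C)(C)C` | intermediate
14 | prop-2-yn-1-ol | `C#CCO` | starting material
15 | alkenylmagnesium alkoxide: chloromagnesium (2Z)-3-(chloromagnesio)-2-(propan-2-yl)prop-2-en-1-olate (C–Mg cis to CH2O) | `CC(C)/C(CO[Mg]Cl)=C/[Mg]Cl` | intermediate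
16 | (2Z)-3-iodo-2-(propan-2-yl)prop-2-en-1-ol (iodine cis to CH2OH) | `CC(C)/C(CO)=C/I` | intermediate
17 | (1Z)-2-(bromomethyl)-1-iodo-3-methylbut-1-ene (iodine cis to CH2Br) | `CC(C)/C(CBr)=C/I` | intermediate
18 | lithium enolate: lithium (3R,6E)-6-methyl-3-[(triethylsilyl)oxy]-11-(trimethylsilyl)undeca-1,6-dien-10-yn-2-olate | `[Li]OC(=C)[C@H](O[Si](CC)(CC)CC)CC/C(C)=C/CCC#C[Si](C)(C)C` | intermediate
19 | (1E,6R,9E)-1-iodo-9-methyl-2-(propan-2-yl)-6-[(triethylsilyl)oxy]-14-(trimethylsilyl)tetradeca-1,9-dien-13-yn-5-one (iodine still cis to the CH2 branch) | `CC(C)/C(CCC(=O)[C@H](O[Si](CC)(CC)CC)CC/C(C)=C/CCC#C[Si](C)(C)C)=C/I` | intermediate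
20 | epoxide: (1E,6R)-1-iodo-8-{(2R,3R)-2-methyl-3-[4-(trimethylsilyl)but-3-yn-1-yl]oxiran-2-yl}-2-(propan-2-yl)-6-[(triethylsilyl)oxy]oct-1-en-5-one | `CC(C)/C(CCC(=O)[C@H](O[Si](CC)(CC)CC)CC[C@@]1(C)O[C@@H]1CCC#C[Si](C)(C)C)=C/I` | intermediate
21 | (4E)-1-{(2R,5S)-5-[(1R)-1-hydroxy-5-(trimethylsilyl)pent-4-yn-1-yl]-5-methyloxolan-2-yl}-5-iodo-4-(propan-2-yl)pent-4-en-1-one | `CC(C)/C(CCC(=O)[C@H]1CC[C@](C)(O1)[C@H](O)CCC#C[Si](C)(C)C)=C/I` | intermediate
22 | silylalkyne diol: (1R)-1-{(2S,5R)-5-[(2S,5E)-2-hydroxy-6-iodo-5-(propan-2-yl)hex-5-en-2-yl]-2-methyloxolan-2-yl}-5-(trimethylsilyl)pent-4-yn-1-ol | `CC(C)/C(CC[C@](C)(O)[C@H]1CC[C@](C)(O1)[C@H](O)CCC#C[Si](C)(C)C)=C/I` | intermediate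
23 | (1R)-1-{(2S,5R)-5-[(2S,5E)-2-hydroxy-6-iodo-5-(propan-2-yl)hex-5-en-2-yl]-2-methyloxolan-2-yl}pent-4-yn-1-ol | `CC(C)/C(CC[C@](C)(O)[C@H]1CC[C@](C)(O1)[C@H](O)CCC#C)=C/I` | intermediate
24 | alkenylalane: the (E)-alkenyl(dimethyl)alane from 23, AlMe2 on the former terminal alkyne carbon cis to the new methyl, both hydroxyls as OAlMe2 | `CC(C)/C(CC[C@](C)(O[Al](C)C)[C@H]1CC[C@](C)(O1)[C@H](O[Al](C)C)CC/C(C)=C/[Al](C)C)=C/I` | intermediate
25 | (1S,2R,5E,7E,11S,12R)-1,5,11-trimethyl-8-(propan-2-yl)-15-oxabicyclo[10.2.1]pentadeca-5,7-diene-2,11-diol | `O[C@@H]1CC/C(C)=C/C=C(/C(C)C)CC[C@](C)(O)[C@H]2CC[C@]1(C)O2` | intermediate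
26 | (1S,2R,5E,7E,11S,12R)-11-hydroxy-1,5,11-trimethyl-8-(propan-2-yl)-15-oxabicyclo[10.2.1]pentadeca-5,7-dien-2-yl acetate | `CC(=O)O[C@@H]1CC/C(C)=C/C=C(/C(C)C)CC[C@](C)(O)[C@H]2CC[C@]1(C)O2` | target

## Step count and risks

Total step count: 14. Longest linear sequence: 9 steps (4, 5, 6, 7, 10, 11, 12, 13, 14; the chain 1, 2, 3, 7, 10–14 is equally long). The east branch (8, 9) enters at step 10.

The three steps most likely to fail:

Step 13, the proposed new ring closure. The alkenyl iodide may be methylated by residual methyl–metal species, or the alkenylalane may be protonated before it closes the ring at high dilution. The fallback uses known chemistry and sets out from 23. After the same AlMe3/Cp2ZrCl2 methylalumination, the alkenylalane is quenched with 2-isopropoxy-4,4,5,5-tetramethyl-1,3,2-dioxaborolane (aluminium-to-boron transmetalation). The stable (1R,4E)-1-{(2S,5R)-5-[(2S,5E)-2-hydroxy-6-iodo-5-(propan-2-yl)hex-5-en-2-yl]-2-methyloxolan-2-yl}-4-methyl-5-(4,4,5,5-tetramethyl-1,3,2-dioxaborolan-2-yl)pent-4-en-1-ol F1 is isolated. A Suzuki–Miyaura macrocyclisation (PdCl2(dppf), AsPh3, Cs2CO3, THF/DMF/H2O, 0.001 M, 23 °C) then closes the same C6–C7 bond and comes back to the route at 25.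

Step 11, the Shi epoxidation and cyclisation. The dioxirane may attack the alkenyl iodide, and opening of the epoxide by methanol may compete with ring closure. The fallback builds the oxolane before the iodide-bearing east fragment arrives and sets out from 13. The same Shi epoxidation followed by pyridinium p-toluenesulfonate/MeOH gives 1-{(2R,5S)-5-[(1R)-1-hydroxy-5-(trimethylsilyl)pent-4-yn-1-yl]-5-methyloxolan-2-yl}ethan-1-one F2. Et3SiCl/imidazole gives its silyl ether 1-{(2R,5S)-5-methyl-5-[(1R)-1-[(triethylsilyl)oxy]-5-(trimethylsilyl)pent-4-yn-1-yl]oxolan-2-yl}ethan-1-one F3. LiN(iPr)2 and then 17 give (4E)-5-iodo-1-{(2R,5S)-5-methyl-5-[(1R)-1-[(triethylsilyl)oxy]-5-(trimethylsilyl)pent-4-yn-1-yl]oxolan-2-yl}-4-(propan-2-yl)pent-4-en-1-one F4. MeMgBr under the same chelation control gives (2S,5E)-6-iodo-2-{(2R,5S)-5-methyl-5-[(1R)-1-[(triethylsilyl)oxy]-5-(trimethylsilyl)pent-4-yn-1-yl]oxolan-2-yl}-5-(propan-2-yl)hex-5-en-2-ol F5. Bu4NF (THF, 23 °C) removes both silyl groups and comes back to the route at 23.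

Step 6, the iodination. Hydroxy ketone 10 sits largely as its cyclic hemiketal, whose anomeric hydroxyl can be activated in place of the primary one. The fallback avoids the hemiketal and sets out from 9. MeNH(OMe)·HCl/iPrMgCl (THF, −20 °C) opens the lactone to the open-chain (2R)-4-hydroxy-N-methoxy-N-methyl-2-[(triethylsilyl)oxy]butanamide F6. I2/PPh3/imidazole gives (2R)-4-iodo-N-methoxy-N-methyl-2-[(triethylsilyl)oxy]butanamide F7. MeMgBr (THF, −78 → 0 °C) converts the Weinreb amide into the methyl ketone and comes back to the route at 11.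

## Further compounds

F1 | step 13 | (1R,4E)-1-{(2S,5R)-5-[(2S,5E)-2-hydroxy-6-iodo-5-(propan-2-yl)hex-5-en-2-yl]-2-methyloxolan-2-yl}-4-methyl-5-(4,4,5,5-tetramethyl-1,3,2-dioxaborolan-2-yl)pent-4-en-1-ol | `CC(C)/C(CC[C@](C)(O)[C@H]1CC[C@](C)(O1)[C@H](O)CC/C(C)=C/B1OC(C)(C)C(C)(C)O1)=C/I`
F2 | step 11 | 1-{(2R,5S)-5-[(1R)-1-hydroxy-5-(trimethylsilyl)pent-4-yn-1-yl]-5-methyloxolan-2-yl}ethan-1-one | `CC(=O)[C@H]1CC[C@](C)(O1)[C@H](O)CCC#C[Si](C)(C)C`
F3 | step 11 | 1-{(2R,5S)-5-methyl-5-[(1R)-1-[(triethylsilyl)oxy]-5-(trimethylsilyl)pent-4-yn-1-yl]oxolan-2-yl}ethan-1-one | `CC(=O)[C@H]1CC[C@](C)(O1)[C@H](O[Si](CC)(CC)CC)CCC#C[Si](C)(C)C`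
F4 | step 11 | (4E)-5-iodo-1-{(2R,5S)-5-methyl-5-[(1R)-1-[(triethylsilyl)oxy]-5-(trimethylsilyl)pent-4-yn-1-yl]oxolan-2-yl}-4-(propan-2-yl)pent-4-en-1-one | `CC(C)/C(CCC(=O)[C@H]1CC[C@](C)(O1)[C@H](O[Si](CC)(CC)CC)CCC#C[Si](C)(C)C)=C/I`
F5 | step 11 | (2S,5E)-6-iodo-2-{(2R,5S)-5-methyl-5-[(1R)-1-[(triethylsilyl)oxy]-5-(trimethylsilyl)pent-4-yn-1-yl]oxolan-2-yl}-5-(propan-2-yl)hex-5-en-2-ol | `CC(C)/C(CC[C@](C)(O)[C@H]1CC[C@](C)(O1)[C@H](O[Si](CC)(CC)CC)CCC#C[Si](C)(C)C)=C/I`
F6 | step 6 | (2R)-4-hydroxy-N-methoxy-N-methyl-2-[(triethylsilyl)oxy]butanamide | `CON(C)C(=O)[C@H](O[Si](CC)(CC)CC)CCO`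
F7 | step 6 | (2R)-4-iodo-N-methoxy-N-methyl-2-[(triethylsilyl)oxy]butanamide | `CON(C)C(=O)[C@H](O[Si](CC)(CC)CC)CCI`
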